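**Assumption:** the target SMILES carries no stereodescriptor and the molecule has no stereocentre. The C4–C4' axis (H at C3/C3', 1,1'-binaphthyl-type barrier) is taken as not configurationally fixed, so there is no stereochemistry to set.

## Retrosynthetic overview

1. The obvious C4–C4' homocoupling of a 4-halo/4-triflyloxy-isofraxidin is avoided; the C4–C4' bond is bought in as the central σ-bond of a conjugated diynedioate.
2. Target ⇒ two molecules of 2,4-dimethoxybenzene-1,3-diol + dimethyl hexa-2,4-diynedioate, by a bidirectional double hydroarylation–lactonisation (key step, last step).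
3. Diyne diester ⇒ methyl propiolate (Glaser–Hay). Diol ⇒ 3-hydroxy-2,4-dimethoxybenzaldehyde (Dakin) ⇒ 2-bromoisovanillin (Cu-mediated methoxylation).
4. Ring order: both benzene rings are purchased; both α-pyranone rings are formed together in the final step, which delivers the free 7,7'-OH groups with no protecting groups.

## Route

**Step 1**
Reactants: 1, 2-bromo-3-hydroxy-4-methoxybenzaldehyde (2-bromoisovanillin)
Product: 2, 3-hydroxy-2,4-dimethoxybenzaldehyde
Conditions: NaOMe (5 equiv, 25% in MeOH), CuCl (0.3 equiv), DMF, 110 °C, N2; then aq. HCl
Reagents that add atoms: sodium methoxide, [Na+].[O-]C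
Why: Cu(I)-mediated Ullmann-type methoxylation of an aryl bromide ortho to a phenoxide (the bromovanillin → syringaldehyde reaction type); the non-enolisable, phenoxide-deactivated aldehyde tolerates the conditions.

**Step 2**
Reactants: 2, 3-hydroxy-2,4-dimethoxybenzaldehyde
Product: 3, 2,4-dimethoxybenzene-1,3-diol
Conditions: 30% H2O2 (1.3 equiv), cat. H2SO4, MeOH, 0 °C → rt; Na2S2O3 quench; use promptly under N2
Reagents that add atoms: hydrogen peroxide, OO
Why: Acid-catalysed Dakin (Baeyer–Villiger-type) oxidation in which the aryl group, made electron-rich by ortho- and para-OMe, migrates to oxygen and the aryl formate is methanolysed in situ.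

**Step 3**
Reactants: 4, methyl propiolate (2 equiv)
Product: 5, dimethyl hexa-2,4-diynedioate
Conditions: CuCl (10 mol%), TMEDA (10 mol%), O2 (1 atm), acetone, rt; handle cold and in solution (vesicant)
Reagents that add atoms: none
Why: Glaser–Hay oxidative homocoupling of a terminal alkynoate builds the C(sp)–C(sp) bond that becomes C4–C4' of the target.

**Step 4 (key step)**
Reactants: 3, 2,4-dimethoxybenzene-1,3-diol (2.3 equiv); 5, dimethyl hexa-2,4-diynedioate (1 equiv, added slowly)
Product: 6, 7,7'-dihydroxy-6,6',8,8'-tetramethoxy-4,4'-bi-2H-chromene-2,2'-dione
Conditions: Pd(OAc)2 (5 mol%), TFA/CH2Cl2 (3:1), 0 °C → rt (warm to 40 °C if the mono-annulated intermediate persists), N2, 24–48 h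
Reagents that add atoms: none
Why: Proposed new method: a two-fold Pd(II)/TFA hydroarylation–lactonisation on a conjugated diynedioate, in which each ester polarises its own alkyne so that C6 of 3 (para to the free 3-OH and the only position ortho to an OH) attacks the β-carbon (C3, then C4 of 5, already bonded to each other) anti to Pd, protodemetalation gives the Z-2-hydroxycinnamate, and TFA-driven lactonisation with loss of MeOH gives first a transient 4-(alkynyl)coumarin (not isolated) and then the bicoumarin, so the hindered axis is assembled by attack on an unhindered sp carbon and not by biaryl coupling; the closest known reaction is the Fujiwara–Kitamura Pd(OAc)2/TFA coupling of electron-rich phenols with 3-aryl- and 3-alkyl-propiolates to give 4-substituted coumarins; no stereocentre is formed.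

Atom balance for Step 4: 2 × C8H10O4 + C8H6O4 − 2 CH3OH = C22H18O10, which is the target.

## Compound list

1 | 2-bromo-3-hydroxy-4-methoxybenzaldehyde | COc1ccc(C=O)c(Br)c1O | starting material
2 | 3-hydroxy-2,4-dimethoxybenzaldehyde | COc1ccc(C=O)c(OC)c1O | intermediate
3 | 2,4-dimethoxybenzene-1,3-diol | COc1ccc(O)c(OC)c1O | intermediate
4 | methyl propiolate | C#CC(=O)OC | starting material
5 | dimethyl hexa-2,4-diynedioate | COC(=O)C#CC#CC(=O)OC | intermediate
6 | 7,7'-dihydroxy-6,6',8,8'-tetramethoxy-4,4'-bi-2H-chromene-2,2'-dione | COc1cc2c(-c3cc(=O)oc4c(OC)c(O)c(OC)cc34)cc(=O)oc2c(OC)c1O | target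

## Summary

Total steps: 4.
Longest linear sequence: 3 (1 → 2 → 3 → 6); Step 3 is a one-step side branch.

Steps most likely to fail:

1. **Step 4 (double annulation).** Risks are wrong-carbon attack in the second hydroarylation (α-carbon, giving a benzofuranone), 5-exo O-cyclisation of the ortho-OH onto the remaining ynoate, or stalling at the mono-annulated stage.
   Fallback: tether the nucleophile. Acylate 2,3,4-trimethoxyphenol with propiolic acid (DCC), Hay-couple to the bis(aryl) hexa-2,4-diynedioate, and run a double intramolecular 6-endo hydroarylation (JohnPhosAu(MeCN)SbF6 or Pd(OAc)2/TFA), where the tether forces attack at the β-carbon and no free OH is present. Then cleave the two central 7,7'-OMe groups selectively (AlCl3 or LiCl/DMF).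

2. **Step 1 (Cu methoxylation).** Risks are hydrodebromination to isovanillin or aldehyde degradation in hot methoxide.
   Fallback: make diol 3 from 2,6-dimethoxyphenol instead. Protect as the MOM ether, lithiate ortho to OMe (n-BuLi/TMEDA), trap with B(OMe)3 and oxidise with H2O2, then remove MOM with HCl/MeOH.

3. **Step 2 (Dakin on a free, very electron-rich phenol).** Risk is over-oxidation of the tetra-oxygenated diol.
   Fallback: carry the 7-oxygen as a methyl ether. Dakin-oxidise commercial 2,3,4-trimethoxybenzaldehyde to 2,3,4-trimethoxyphenol, use it in the annulation with 5, and unveil the 7,7'-OH groups last by selective demethylation of the central, carbonyl-conjugated methoxy groups.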